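The runs were computed from invented constants; the scatter is artificial.

I begin with a leftover.

all flasks: free catalyst 0.20 mM; stray impurity 42 µM

| flask | left-handed substrate | right-handed substrate | partner | protic impurity | remark | time |
|---|---|---|---|---|---|---|
| north | 10 mM | 10 mM | 12 mM | 2 mM | run made earlier |  |
| west | 15 mM | 15 mM | 12 mM | 2 mM | run made earlier |  |
| flask | 20 mM | 20 mM | 12.0 mM | 2.00 mM |  | 25 min |

| run | time / min | left-handed substrate / % | right-handed substrate / % |
|---|---|---|---|
| north | 1.00 | 48.0 | 49.2 |
| north | 3.00 | 43.1 | 46.0 |
| north | 5.00 | 41.9 | 46.4 |
| north | 8.00 | 38.7 | 45.9 |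
| north | 12.0 | 36.3 | 42.8 |
| north | 15.0 | 35.9 | 43.9 |
| west | 2.50 | 45.9 | 48.5 |
| west | 5.00 | 45.4 | 46.9 |
| west | 8.00 | 39.5 | 45.7 |
| west | 10.0 | 40.4 | 43.4 |
| west | 12.0 | 39.4 | 46.7 |
| west | 15.0 | 35.5 | 44.2 |

(scatter of a reading: 1 percentage point)

1. part of the left-handed substrate and right-handed substrate charged together that has reacted at 25 min
2. excess of left-handed product over right-handed product in the product at 25 min
3. excess of right-handed substrate over left-handed substrate among what is left of the two at 25 min

- free catalyst is single-handed; left-handed substrate and right-handed substrate are mirror images of each other, charged as a racemate, each of them at the stated concentration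
- the analysis behind the earlier runs scatters by 1 percentage point, standard deviation
- an excess is below zero if the other one leads

1. If the protic impurity takes one partner each, it leaves 10.0 mM of partner in the flask. Divided by the 40.0 mM of substrate charged, that gives 25.0%. This is the allowance: the part of the racemate that the remaining partner can convert, which makes partner the limiting reagent. I assume the impurity's share here, since the readings do not show it.

2. But an allowance is a ceiling, not an arrival. At 15.0 min, the north run reads 20.2% converted, or 4.04 mM. The west run reads 20.3% converted, or 6.09 mM.

3. I let the unused allowance decay exponentially. That gives 0.0345 min⁻¹ for north and 0.0626 min⁻¹ for west. If the decay follows the substrate charge, their ratio should be 1.50, but it is 1.81. These are single readings with a scatter of 1 percentage point, so I average per mM of charge and scale to the flask: 0.0762 min⁻¹.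

4. At 25 min, my c is the allowance times the used fraction: 21.3%. Doesn't falling substrate spoil this? The rates I read already carry a fall of substrate: the north run reads 20.2% converted, close to my c.

5. The left-to-right rate ratio at any moment is the selectivity factor times [left-handed substrate]/[right-handed substrate], so it drifts down as conversion rises. I therefore read the excesses where the runs stand near my c. Their mean gap is 8.4 points at 20.2%, close to my c, and as a reading with the scatter of those points this gives my eP 41.6% and my eS 10.5%.

The forecast says 24%, 38% and 12%, with partner “capping c at 25%”; my c is lower.

The flask gives c 21.0%, eP 35.7% and eS 9.50%.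

    partner + free catalyst + left-handed substrate → free catalyst + left-handed product (k = 3700 L² mol⁻² s⁻¹)
    partner + free catalyst + right-handed substrate → free catalyst + right-handed product (k = 1600 L² mol⁻² s⁻¹)
    partner + protic impurity → quenched reagent (k = 7.60 L mol⁻¹ s⁻¹)
    free catalyst ⇌ dormant form (K = 11.0, k = 0.180 s⁻¹)
    free catalyst + stray impurity → spent catalyst (k = 1.40 × 10⁵ L mol⁻¹ s⁻¹)

At 25.0 min, the flask still holds 13.3% of its partner, or 1.59 mM, and its conversion has used 84.0% of the allowance of 25.0%. The same flask charged with 4.8 mM of partner has an allowance of 7.00% and reaches 6.20%.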